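**Retrosynthetic overview**

1. Target 26 comes from hexabenzyl ether 25 by hydrogenolysis, and 25 from bis-2H-chromene 23 by twofold hydroboration–oxidation. The strategy rests on one feature: ring C (O1, C2, C3, C4) and ring F (O1', C2', C3', C4') each carry a trans C2-aryl/C3-hydroxyl pair beside a C4 that is CH–ring D in ring C and CH2 in ring F, the pattern left by borane adding anti to the C2 aryl group of a 2-aryl-2H-chromene.
2. 23 comes from tetraene 22 by double ring-closing metathesis: C3'=C4' closes ring F first (25 °C) and C3=C4 closes ring C second (80 °C) in the same flask.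
3. 22 comes from vinylphenol 20 and cinnamyl carbonate 17 by iridium-catalysed branched allylic etherification, which sets C2'.
4. 17 comes from aryl bromide 12 (lithiation) and ketone 8 (addition, then dehydration to the 1,1-diarylethylene); 8 comes from acetophenone 6 and carbonate 5 by the same iridium etherification, which sets C2.
5. 5, 12 and 20 come from 3,4-bis(benzyloxy)benzaldehyde 1 (used twice), triethyl phosphonoacetate 2 and 4-(benzyloxy)-2-hydroxybenzaldehyde 18.

Key step: step 15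

Ring letters: A = benzo ring of the upper chromane, C = upper pyran, E = aryl group on C2, D = central catechol ring, F = lower pyran, G = benzo ring of the lower chromane.

Assumption: the (Sa,Sc,Sc) enantiomer of O,O'-(1,1'-binaphthalene-2,2'-diyl) N,N-bis(1-phenylethyl)phosphoramidite is taken to give the (S)-configured branched aryl ethers from (E)-cinnamyl carbonates; the sense would be checked on 8 and the (Ra,Rc,Rc) ligand used in steps 4 and 14 if it proved opposite.

**Route**

Step 1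
Reactants: 1 3,4-bis(benzyloxy)benzaldehyde; 2 triethyl phosphonoacetate
Product: 3 ethyl (2E)-3-[3,4-bis(benzyloxy)phenyl]prop-2-enoate
Conditions: LiCl, DBU, MeCN, 25 °C
Reagents that add atoms: none
Why: Horner–Wadsworth–Emmons olefination under Masamune–Roush conditions of a non-enolisable aryl aldehyde with a stabilised phosphonate should give the (E)-cinnamate.

Step 2
Reactants: 3 ethyl (2E)-3-[3,4-bis(benzyloxy)phenyl]prop-2-enoate
Product: 4 (2E)-3-[3,4-bis(benzyloxy)phenyl]prop-2-en-1-ol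
Conditions: i-Bu2AlH (2.5 equiv), CH2Cl2, −78→0 °C; aq. potassium sodium tartrate
Reagents that add atoms: none
Why: 1,2-reduction of the conjugated ester by i-Bu2AlH at low temperature should give the allylic alcohol without touching the alkene or the benzyl ethers.

Step 3
Reactants: 4 (2E)-3-[3,4-bis(benzyloxy)phenyl]prop-2-en-1-ol
Product: 5 (2E)-3-[3,4-bis(benzyloxy)phenyl]prop-2-en-1-yl methyl carbonate
Conditions: ClCO2Me, pyridine, CH2Cl2, 0 °C
Reagents that add atoms: methyl chloroformate, COC(=O)Cl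
Why: O-acylation of the primary allylic alcohol with a chloroformate installs the carbonate leaving group needed for iridium allyl formation.

Step 4
Reactants: 6 1-[4-(benzyloxy)-2-hydroxyphenyl]ethan-1-one; 5 (2E)-3-[3,4-bis(benzyloxy)phenyl]prop-2-en-1-yl methyl carbonate
Product: 8 1-[4-(benzyloxy)-2-{[(1S)-1-[3,4-bis(benzyloxy)phenyl]prop-2-en-1-yl]oxy}phenyl]ethan-1-one, via sodium 2-acetyl-5-(benzyloxy)phenolate 7 (not isolated)
Conditions: NaH (1.0 equiv per 6), THF, 0 °C; then 5 (limiting), [Ir(cod)Cl]2 (2 mol %), (Sa,Sc,Sc)-phosphoramidite (4 mol %, pre-activated with n-PrNH2, volatiles removed), THF, 25→50 °C, stopped at full conversion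
Reagents that add atoms: none
Why: Iridium-catalysed asymmetric allylic etherification, in which the iridium–phosphoramidite complex ionises the linear carbonate and the aryloxide attacks the aryl-substituted allyl terminus, should give the branched ether with C2 set by the ligand (catalyst control).

Step 5
Reactants: 1 3,4-bis(benzyloxy)benzaldehyde
Product: 9 4,5-bis(benzyloxy)-2-bromobenzaldehyde
Conditions: Br2 (1.05 equiv), NaOAc, AcOH, 25 °C
Reagents that add atoms: bromine, BrBr
Why: Electrophilic aromatic bromination goes para to the 3-benzyloxy group and ortho to the formyl group, as in the veratraldehyde series, and NaOAc buffers the HBr that would attack the benzyl ethers.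

Step 6
Reactants: 9 4,5-bis(benzyloxy)-2-bromobenzaldehyde; 2 triethyl phosphonoacetate
Product: 10 ethyl (2E)-3-[4,5-bis(benzyloxy)-2-bromophenyl]prop-2-enoate
Conditions: LiCl, DBU, MeCN, 25 °C
Reagents that add atoms: none
Why: Horner–Wadsworth–Emmons olefination as in step 1 should give the (E)-ester, the aryl bromide being inert to the mild base.

Step 7
Reactants: 10 ethyl (2E)-3-[4,5-bis(benzyloxy)-2-bromophenyl]prop-2-enoate
Product: 11 (2E)-3-[4,5-bis(benzyloxy)-2-bromophenyl]prop-2-en-1-ol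
Conditions: i-Bu2AlH (2.5 equiv), CH2Cl2, −78→0 °C; aq. potassium sodium tartrate
Reagents that add atoms: none
Why: 1,2-reduction of the ester by i-Bu2AlH as in step 2 leaves the aryl bromide untouched.

Step 8
Reactants: 11 (2E)-3-[4,5-bis(benzyloxy)-2-bromophenyl]prop-2-en-1-ol
Product: 12 {[(2E)-3-[4,5-bis(benzyloxy)-2-bromophenyl]prop-2-en-1-yl]oxy}(tert-butyl)dimethylsilane
Conditions: TBSCl, imidazole, DMF, 25 °C
Reagents that add atoms: tert-butyldimethylsilyl chloride, CC(C)(C)[Si](C)(C)Cl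
Why: Silylation masks the hydroxyl proton so that the bromide can be exchanged for lithium in the next step.

Step 9
Reactants: 12 {[(2E)-3-[4,5-bis(benzyloxy)-2-bromophenyl]prop-2-en-1-yl]oxy}(tert-butyl)dimethylsilane; 8 1-[4-(benzyloxy)-2-{[(1S)-1-[3,4-bis(benzyloxy)phenyl]prop-2-en-1-yl]oxy}phenyl]ethan-1-one
Product: 14 1-[4,5-bis(benzyloxy)-2-{(1E)-3-[(tert-butyldimethylsilyl)oxy]prop-1-en-1-yl}phenyl]-1-[4-(benzyloxy)-2-{[(1S)-1-[3,4-bis(benzyloxy)phenyl]prop-2-en-1-yl]oxy}phenyl]ethan-1-ol (both epimers at the carbinol carbon), via ring-D aryllithium 13 (not isolated)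
Conditions: n-BuLi (1.05 equiv per 12), THF, −78 °C, 15 min; then 8 (0.8 equiv), −78→−30 °C; H2O
Reagents that add atoms: none
Why: Bromine–lithium exchange followed by 1,2-addition of the aryllithium to the methyl ketone, which at −78 °C should outrun enolisation; the new carbinol centre needs no control because step 10 destroys it.

Step 10
Reactants: 14 the tertiary carbinol of step 9
Product: 15 tert-butyl{[(2E)-3-(4,5-bis(benzyloxy)-2-{1-[4-(benzyloxy)-2-{[(1S)-1-[3,4-bis(benzyloxy)phenyl]prop-2-en-1-yl]oxy}phenyl]ethenyl}phenyl)prop-2-en-1-yl]oxy}dimethylsilane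
Conditions: Burgess reagent (MeO2CN–SO2NEt3 inner salt, 2 equiv), THF, 25→50 °C; chromatography on Et3N-washed silica
Reagents that add atoms: none
Why: Burgess dehydration of the tertiary bis-benzylic alcohol can only remove a methyl hydrogen and so gives the 1,1-diarylethylene under neutral conditions, avoiding the acid that would ionise the allylic aryl ether.

Step 11
Reactants: 15 the silyl ether of step 10
Product: 16 (2E)-3-(4,5-bis(benzyloxy)-2-{1-[4-(benzyloxy)-2-{[(1S)-1-[3,4-bis(benzyloxy)phenyl]prop-2-en-1-yl]oxy}phenyl]ethenyl}phenyl)prop-2-en-1-ol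
Conditions: n-Bu4NF (1.2 equiv), THF, 0→25 °C
Reagents that add atoms: none
Why: Fluoride cleavage of the primary silyl ether is selective, since benzyl ethers, the allylic aryl ether and the alkenes do not react with fluoride.

Step 12
Reactants: 16 the allylic alcohol of step 11
Product: 17 (2E)-3-(4,5-bis(benzyloxy)-2-{1-[4-(benzyloxy)-2-{[(1S)-1-[3,4-bis(benzyloxy)phenyl]prop-2-en-1-yl]oxy}phenyl]ethenyl}phenyl)prop-2-en-1-yl methyl carbonate
Conditions: ClCO2Me, pyridine (excess), CH2Cl2, 0 °C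
Reagents that add atoms: methyl chloroformate, COC(=O)Cl
Why: O-acylation as in step 3, with excess pyridine keeping the medium basic for the acid-sensitive 1,1-diarylethylene.

Step 13
Reactants: 18 4-(benzyloxy)-2-hydroxybenzaldehyde
Product: 20 5-(benzyloxy)-2-ethenylphenol, via potassium 5-(benzyloxy)-2-formylphenolate 19 (not isolated)
Conditions: Ph3PCH3Br (2.5 equiv), KOtBu (2.5 equiv), THF, 0 °C; then 18, 0→25 °C; cold dilute HCl to pH 6; used promptly
Reagents that add atoms: methyltriphenylphosphonium bromide, C[P+](c1ccccc1)(c1ccccc1)c1ccccc1.[Br-]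
Why: Wittig methylenation with excess non-stabilised ylide, one equivalent of base being consumed by the phenol, is the standard conversion of salicylaldehydes into 2-vinylphenols.

Step 14
Reactants: 20 5-(benzyloxy)-2-ethenylphenol; 17 the cinnamyl carbonate of step 12
Product: 22 4-(benzyloxy)-2-{[(1S)-1-(4,5-bis(benzyloxy)-2-{1-[4-(benzyloxy)-2-{[(1S)-1-[3,4-bis(benzyloxy)phenyl]prop-2-en-1-yl]oxy}phenyl]ethenyl}phenyl)prop-2-en-1-yl]oxy}-1-ethenylbenzene, via lithium 5-(benzyloxy)-2-ethenylphenolate 21 (not isolated)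
Conditions: n-BuLi (1.0 equiv per 20), THF, −78→0 °C; then 17 (limiting, 0.5 equiv), [Ir(cod)Cl]2 (4 mol %), (Sa,Sc,Sc)-phosphoramidite (8 mol %, pre-activated with n-PrNH2, volatiles removed), THF, 25→40 °C
Reagents that add atoms: none
Why: Iridium-catalysed asymmetric allylic etherification as in step 4, with the electron-rich aryloxide attacking the ring-D-substituted allyl terminus so that C2' is set by the ligand irrespective of the remote C2 centre (catalyst control).

Step 15
Reactants: 22 the tetraene of step 14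
Product: 23 (2S)-7-(benzyloxy)-2-[3,4-bis(benzyloxy)phenyl]-4-{4,5-bis(benzyloxy)-2-[(2S)-7-(benzyloxy)-2H-chromen-2-yl]phenyl}-2H-chromene
Conditions: second-generation Grubbs catalyst (H2IMes)(PCy3)Cl2Ru=CHPh (5 mol %), 1,4-benzoquinone (20 mol %), toluene (0.005 M), 25 °C until ring F is closed; then a further 5 mol % catalyst, 80 °C, argon sparge
Reagents that add atoms: none
Why: The ruthenium benzylidene exchanges onto a terminal CH=CH2 group (the ring-G styrene or an O-bound 1-arylallyl group), the new alkylidene adds [2+2] to the alkene held ortho on the same aryl ether, and cycloreversion of the ruthenacyclobutane expels ethylene and leaves C3'=C4' and then C3=C4. The closest known reaction type is the ring-closing metathesis of 2-vinylphenyl and 2-(1-arylvinyl)phenyl allyl ethers to 2H-chromenes and 4-aryl-2H-chromenes. Ring F closes as a six-membered ring between two monosubstituted alkenes (cis-disubstituted product), and ring C closes as a six-membered ring in which the tethered alkylidene engages the 1,1-diarylethylene, a partner that is inert between molecules, to give the trisubstituted C3=C4. No stereocentre is formed; C2 and C2' are sp3 spectators set in steps 4 and 14, and they later direct borane in step 16. The step needs ring closure over cross-metathesis and the correct pairing, because the C2' vinyl group could also close onto the 1-arylvinyl group of ring D to give a five-membered indene. The pairing is secured by running first at 25 °C, where only the fast vinyl/vinyl closure of ring F proceeds and consumes the C2' vinyl group, before heating lets the 1,1-diarylethylene react with its only remaining partner, while dilution and ethylene removal disfavour oligomers and 1,4-benzoquinone suppresses ruthenium hydride migration of the allyl ether double bonds.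

Step 16
Reactants: 23 the bis-2H-chromene of step 15
Product: 25 (2R,3S,4R)-7-(benzyloxy)-2-[3,4-bis(benzyloxy)phenyl]-4-{4,5-bis(benzyloxy)-2-[(2R,3S)-7-(benzyloxy)-3-hydroxy-3,4-dihydro-2H-chromen-2-yl]phenyl}-3,4-dihydro-2H-chromen-3-ol, via bis(3-boryl)flavan adduct 24 (not isolated)
Conditions: BH3·SMe2 (6 equiv), THF, 0→25 °C; then 3 M NaOH, 30 % H2O2, 0→25 °C
Reagents that add atoms: borane–dimethyl sulfide, [BH3-][S+](C)C (boron in 24, hydrogen in 25); hydrogen peroxide, OO (the two hydroxyl oxygens)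
Why: Hydroboration–oxidation, in which borane adds syn across each C3=C4 bond from the face opposite the C2 aryl group with boron on C3 or C3' (C4 is fully substituted in ring C and is the donor-stabilised benzylic carbon in ring F) and peroxide oxidation with retention gives the 2,3-trans alcohols and, since H and B enter on the same face, the 3,4-trans arrangement of ring D in ring C.

Step 17
Reactants: 25 the hexabenzyl ether of step 16
Product: 26 (2R,3S,4R)-2-(3,4-dihydroxyphenyl)-4-{4,5-dihydroxy-2-[(2R,3S)-3,7-dihydroxy-3,4-dihydro-2H-chromen-2-yl]phenyl}-3,4-dihydro-2H-chromene-3,7-diol (CNP0244903.3)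
Conditions: H2 (1 atm), Pd(OH)2/C, THF–MeOH (1:1), 25 °C, degassed solvents
Reagents that add atoms: none
Why: Hydrogenolysis of the six benzyl ethers under neutral conditions leaves the pyran C–O bonds, the diarylmethine C4–H and all five stereocentres untouched, as in the usual last step of benzyl-protected flavan-3-ol syntheses.

**Compound list**

1 | 3,4-bis(benzyloxy)benzaldehyde | O=Cc1ccc(OCc9ccccc9)c(OCc9ccccc9)c1 | starting material
2 | triethyl phosphonoacetate | CCOC(=O)CP(=O)(OCC)OCC | starting material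
3 | ethyl (2E)-3-[3,4-bis(benzyloxy)phenyl]prop-2-enoate | CCOC(=O)/C=C/c1ccc(OCc9ccccc9)c(OCc9ccccc9)c1 | intermediate
4 | (2E)-3-[3,4-bis(benzyloxy)phenyl]prop-2-en-1-ol | OC/C=C/c1ccc(OCc9ccccc9)c(OCc9ccccc9)c1 | intermediate
5 | (2E)-3-[3,4-bis(benzyloxy)phenyl]prop-2-en-1-yl methyl carbonate | COC(=O)OC/C=C/c1ccc(OCc9ccccc9)c(OCc9ccccc9)c1 | intermediate
6 | 1-[4-(benzyloxy)-2-hydroxyphenyl]ethan-1-one | CC(=O)c1ccc(OCc9ccccc9)cc1O | starting material
7 | sodium 2-acetyl-5-(benzyloxy)phenolate | CC(=O)c1ccc(OCc9ccccc9)cc1[O-].[Na+] | intermediate (not isolated)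
8 | 1-[4-(benzyloxy)-2-{[(1S)-1-[3,4-bis(benzyloxy)phenyl]prop-2-en-1-yl]oxy}phenyl]ethan-1-one | CC(=O)c1ccc(OCc9ccccc9)cc1O[C@H](c1ccc(OCc9ccccc9)c(OCc9ccccc9)c1)C=C | intermediate
9 | 4,5-bis(benzyloxy)-2-bromobenzaldehyde | O=Cc1cc(OCc9ccccc9)c(OCc9ccccc9)cc1Br | intermediate
10 | ethyl (2E)-3-[4,5-bis(benzyloxy)-2-bromophenyl]prop-2-enoate | CCOC(=O)/C=C/c1cc(OCc9ccccc9)c(OCc9ccccc9)cc1Br | intermediate
11 | (2E)-3-[4,5-bis(benzyloxy)-2-bromophenyl]prop-2-en-1-ol | OC/C=C/c1cc(OCc9ccccc9)c(OCc9ccccc9)cc1Br | intermediate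
12 | {[(2E)-3-[4,5-bis(benzyloxy)-2-bromophenyl]prop-2-en-1-yl]oxy}(tert-butyl)dimethylsilane | CC(C)(C)[Si](C)(C)OC/C=C/c1cc(OCc9ccccc9)c(OCc9ccccc9)cc1Br | intermediate
13 | [4,5-bis(benzyloxy)-2-{(1E)-3-[(tert-butyldimethylsilyl)oxy]prop-1-en-1-yl}phenyl]lithium | CC(C)(C)[Si](C)(C)OC/C=C/c1cc(OCc9ccccc9)c(OCc9ccccc9)cc1[Li] | intermediate (not isolated)
14 | 1-[4,5-bis(benzyloxy)-2-{(1E)-3-[(tert-butyldimethylsilyl)oxy]prop-1-en-1-yl}phenyl]-1-[4-(benzyloxy)-2-{[(1S)-1-[3,4-bis(benzyloxy)phenyl]prop-2-en-1-yl]oxy}phenyl]ethan-1-ol, both carbinol epimers | CC(O)(c1cc(OCc9ccccc9)c(OCc9ccccc9)cc1/C=C/CO[Si](C)(C)C(C)(C)C)c1ccc(OCc9ccccc9)cc1O[C@H](c1ccc(OCc9ccccc9)c(OCc9ccccc9)c1)C=C | intermediate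
15 | tert-butyl{[(2E)-3-(4,5-bis(benzyloxy)-2-{1-[4-(benzyloxy)-2-{[(1S)-1-[3,4-bis(benzyloxy)phenyl]prop-2-en-1-yl]oxy}phenyl]ethenyl}phenyl)prop-2-en-1-yl]oxy}dimethylsilane | C=C(c1cc(OCc9ccccc9)c(OCc9ccccc9)cc1/C=C/CO[Si](C)(C)C(C)(C)C)c1ccc(OCc9ccccc9)cc1O[C@H](c1ccc(OCc9ccccc9)c(OCc9ccccc9)c1)C=C | intermediate
16 | (2E)-3-(4,5-bis(benzyloxy)-2-{1-[4-(benzyloxy)-2-{[(1S)-1-[3,4-bis(benzyloxy)phenyl]prop-2-en-1-yl]oxy}phenyl]ethenyl}phenyl)prop-2-en-1-ol | C=C(c1cc(OCc9ccccc9)c(OCc9ccccc9)cc1/C=C/CO)c1ccc(OCc9ccccc9)cc1O[C@H](c1ccc(OCc9ccccc9)c(OCc9ccccc9)c1)C=C | intermediate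
17 | (2E)-3-(4,5-bis(benzyloxy)-2-{1-[4-(benzyloxy)-2-{[(1S)-1-[3,4-bis(benzyloxy)phenyl]prop-2-en-1-yl]oxy}phenyl]ethenyl}phenyl)prop-2-en-1-yl methyl carbonate | C=C(c1cc(OCc9ccccc9)c(OCc9ccccc9)cc1/C=C/COC(=O)OC)c1ccc(OCc9ccccc9)cc1O[C@H](c1ccc(OCc9ccccc9)c(OCc9ccccc9)c1)C=C | intermediate
18 | 4-(benzyloxy)-2-hydroxybenzaldehyde | O=Cc1ccc(OCc9ccccc9)cc1O | starting material
19 | potassium 5-(benzyloxy)-2-formylphenolate | O=Cc1ccc(OCc9ccccc9)cc1[O-].[K+] | intermediate (not isolated)
20 | 5-(benzyloxy)-2-ethenylphenol | C=Cc1ccc(OCc9ccccc9)cc1O | intermediate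
21 | lithium 5-(benzyloxy)-2-ethenylphenolate | C=Cc1ccc(OCc9ccccc9)cc1[O-].[Li+] | intermediate (not isolated)
22 | 4-(benzyloxy)-2-{[(1S)-1-(4,5-bis(benzyloxy)-2-{1-[4-(benzyloxy)-2-{[(1S)-1-[3,4-bis(benzyloxy)phenyl]prop-2-en-1-yl]oxy}phenyl]ethenyl}phenyl)prop-2-en-1-yl]oxy}-1-ethenylbenzene (tetraene) | C=Cc1ccc(OCc9ccccc9)cc1O[C@H](c1cc(OCc9ccccc9)c(OCc9ccccc9)cc1C(=C)c1ccc(OCc9ccccc9)cc1O[C@H](c1ccc(OCc9ccccc9)c(OCc9ccccc9)c1)C=C)C=C | intermediate
23 | (2S)-7-(benzyloxy)-2-[3,4-bis(benzyloxy)phenyl]-4-{4,5-bis(benzyloxy)-2-[(2S)-7-(benzyloxy)-2H-chromen-2-yl]phenyl}-2H-chromene | c9ccccc9COc1ccc2c(c1)O[C@H](c1cc(OCc9ccccc9)c(OCc9ccccc9)cc1C1=C[C@@H](c3ccc(OCc9ccccc9)c(OCc9ccccc9)c3)Oc3cc(OCc9ccccc9)ccc31)C=C2 | intermediate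
24 | bis(3-boryl) adduct of 23, boron on C3 and C3', each trans to the aryl group on the neighbouring C2, drawn as the monoalkylborane | c9ccccc9COc1ccc2c(c1)O[C@H](c1cc(OCc9ccccc9)c(OCc9ccccc9)cc1[C@@H]1c3ccc(OCc9ccccc9)cc3O[C@H](c3ccc(OCc9ccccc9)c(OCc9ccccc9)c3)[C@H]1B)[C@@H](B)C2 | intermediate (not isolated)
25 | (2R,3S,4R)-7-(benzyloxy)-2-[3,4-bis(benzyloxy)phenyl]-4-{4,5-bis(benzyloxy)-2-[(2R,3S)-7-(benzyloxy)-3-hydroxy-3,4-dihydro-2H-chromen-2-yl]phenyl}-3,4-dihydro-2H-chromen-3-ol | c9ccccc9COc1ccc2c(c1)O[C@H](c1cc(OCc9ccccc9)c(OCc9ccccc9)cc1[C@@H]1c3ccc(OCc9ccccc9)cc3O[C@H](c3ccc(OCc9ccccc9)c(OCc9ccccc9)c3)[C@H]1O)[C@@H](O)C2 | intermediate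
26 | (2R,3S,4R)-2-(3,4-dihydroxyphenyl)-4-{4,5-dihydroxy-2-[(2R,3S)-3,7-dihydroxy-3,4-dihydro-2H-chromen-2-yl]phenyl}-3,4-dihydro-2H-chromene-3,7-diol | Oc1ccc2c(c1)O[C@H](c1cc(O)c(O)cc1[C@@H]1c3ccc(O)cc3O[C@H](c3ccc(O)c(O)c3)[C@H]1O)[C@@H](O)C2 | target

**Step count and risks**

Total step count: 17. Longest linear sequence: 12 steps (1 → 9 → 10 → 11 → 12 → 14 → 15 → 16 → 17 → 22 → 23 → 25 → 26, steps 5–12 and 14–17).

Steps most likely to fail:

1. Step 15 (double ring-closing metathesis). The alkylidene on the C2' vinyl group may pair with the 1-arylvinyl group of ring D in an indene closure, or the upper alkylidene may fail to engage the hindered 1,1-diarylethylene and drift into oligomerisation or allyl ether isomerisation. The fallback gives up the twofold format and closes the two rings on different intermediates; it sets out from 15 and comes back at 23. Ring C would be closed alone on 15 with the same ruthenium catalyst (toluene, 80–100 °C), where no second allyl ether exists and the indene pathway is absent, to give (2S)-4-aryl-2H-chromene silyl ether F1. n-Bu4NF would then free allylic alcohol F2, and ClCO2Me/pyridine would give methyl carbonate F3. Iridium-catalysed etherification of F3 with aryloxide 21 under the conditions of step 14 would give chromenyl diene ether F4, and an undemanding single metathesis of F4 (vinyl with allyl ether) would close ring F to give 23.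

2. Step 14 (second iridium etherification). Ionisation and attack at an allyl terminus flanked by the bulky ortho 1-arylvinyl group may be slow and poorly selective, giving linear ether, low control at C2' or re-ionisation of the ether already present. The fallback forms the C2' ether while the ortho substituent is only bromine and makes the hindered diarylethylene afterwards; it sets out from 11 and comes back at 22, replacing steps 8–12 and 14. ClCO2Me/pyridine on 11 would give bromo carbonate F5, and iridium-catalysed etherification with 21 would give (S)-bromo ether F6. Bromine–lithium exchange (n-BuLi, THF, −78 °C, short contact) would give aryllithium F7 (not isolated), trapped at once with ketone 8 to give tertiary carbinol F8. Burgess dehydration of F8 would give 22.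

3. Step 9 (aryllithium addition). Enolisation of the hindered methyl ketone by the basic aryllithium may outpace carbonyl addition and return ketone and protonated arene. The fallback replaces the enolisable ketone by an aldehyde and builds the ethylene carbon by olefination; it sets out from 18 (with 5 and 12) and comes back at 15. NaH on 18 would give sodium 5-(benzyloxy)-2-formylphenolate F9 (not isolated), and iridium-catalysed etherification with 5 as in step 4 would give aldehyde ether F10. Aryllithium 13, made from 12 as in step 9, would add to F10 to give diarylmethanol F11. Dess–Martin oxidation (NaHCO3, CH2Cl2) would give benzophenone F12, and Wittig methylenation (Ph3PCH3Br, KOtBu, THF, reflux) would give 15.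

Step 16 is the step that sets C3, C4 and C3', but it follows the usual regiochemistry and anti-to-aryl facial preference of borane with 2-aryl-2H-chromenes and is ranked just below these three.

**Further compounds**

F1 | step 15 | tert-butyl{[(2E)-3-(4,5-bis(benzyloxy)-2-{(2S)-7-(benzyloxy)-2-[3,4-bis(benzyloxy)phenyl]-2H-chromen-4-yl}phenyl)prop-2-en-1-yl]oxy}dimethylsilane | CC(C)(C)[Si](C)(C)OC/C=C/c1cc(OCc9ccccc9)c(OCc9ccccc9)cc1C1=C[C@@H](c3ccc(OCc9ccccc9)c(OCc9ccccc9)c3)Oc3cc(OCc9ccccc9)ccc31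
F2 | step 15 | (2E)-3-(4,5-bis(benzyloxy)-2-{(2S)-7-(benzyloxy)-2-[3,4-bis(benzyloxy)phenyl]-2H-chromen-4-yl}phenyl)prop-2-en-1-ol | OC/C=C/c1cc(OCc9ccccc9)c(OCc9ccccc9)cc1C1=C[C@@H](c3ccc(OCc9ccccc9)c(OCc9ccccc9)c3)Oc3cc(OCc9ccccc9)ccc31
F3 | step 15 | (2E)-3-(4,5-bis(benzyloxy)-2-{(2S)-7-(benzyloxy)-2-[3,4-bis(benzyloxy)phenyl]-2H-chromen-4-yl}phenyl)prop-2-en-1-yl methyl carbonate | COC(=O)OC/C=C/c1cc(OCc9ccccc9)c(OCc9ccccc9)cc1C1=C[C@@H](c3ccc(OCc9ccccc9)c(OCc9ccccc9)c3)Oc3cc(OCc9ccccc9)ccc31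
F4 | step 15 | (2S)-7-(benzyloxy)-2-[3,4-bis(benzyloxy)phenyl]-4-(4,5-bis(benzyloxy)-2-{(1S)-1-[5-(benzyloxy)-2-ethenylphenoxy]prop-2-en-1-yl}phenyl)-2H-chromene | C=Cc1ccc(OCc9ccccc9)cc1O[C@H](c1cc(OCc9ccccc9)c(OCc9ccccc9)cc1C1=C[C@@H](c3ccc(OCc9ccccc9)c(OCc9ccccc9)c3)Oc3cc(OCc9ccccc9)ccc31)C=C
F5 | step 14 | (2E)-3-[4,5-bis(benzyloxy)-2-bromophenyl]prop-2-en-1-yl methyl carbonate | COC(=O)OC/C=C/c1cc(OCc9ccccc9)c(OCc9ccccc9)cc1Br
F6 | step 14 | 4-(benzyloxy)-2-{[(1S)-1-[4,5-bis(benzyloxy)-2-bromophenyl]prop-2-en-1-yl]oxy}-1-ethenylbenzene | C=Cc1ccc(OCc9ccccc9)cc1O[C@H](c1cc(OCc9ccccc9)c(OCc9ccccc9)cc1Br)C=C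
F7 | step 14 | (4,5-bis(benzyloxy)-2-{(1S)-1-[5-(benzyloxy)-2-ethenylphenoxy]prop-2-en-1-yl}phenyl)lithium | C=Cc1ccc(OCc9ccccc9)cc1O[C@H](c1cc(OCc9ccccc9)c(OCc9ccccc9)cc1[Li])C=C
F8 | step 14 | 1-(4,5-bis(benzyloxy)-2-{(1S)-1-[5-(benzyloxy)-2-ethenylphenoxy]prop-2-en-1-yl}phenyl)-1-[4-(benzyloxy)-2-{[(1S)-1-[3,4-bis(benzyloxy)phenyl]prop-2-en-1-yl]oxy}phenyl]ethan-1-ol, both carbinol epimers | C=Cc1ccc(OCc9ccccc9)cc1O[C@H](c1cc(OCc9ccccc9)c(OCc9ccccc9)cc1C(C)(O)c1ccc(OCc9ccccc9)cc1O[C@H](c1ccc(OCc9ccccc9)c(OCc9ccccc9)c1)C=C)C=C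
F9 | step 9 | sodium 5-(benzyloxy)-2-formylphenolate | O=Cc1ccc(OCc9ccccc9)cc1[O-].[Na+]
F10 | step 9 | 4-(benzyloxy)-2-{[(1S)-1-[3,4-bis(benzyloxy)phenyl]prop-2-en-1-yl]oxy}benzaldehyde | O=Cc1ccc(OCc9ccccc9)cc1O[C@H](c1ccc(OCc9ccccc9)c(OCc9ccccc9)c1)C=C
F11 | step 9 | [4,5-bis(benzyloxy)-2-{(1E)-3-[(tert-butyldimethylsilyl)oxy]prop-1-en-1-yl}phenyl][4-(benzyloxy)-2-{[(1S)-1-[3,4-bis(benzyloxy)phenyl]prop-2-en-1-yl]oxy}phenyl]methanol, both carbinol epimers | OC(c1cc(OCc9ccccc9)c(OCc9ccccc9)cc1/C=C/CO[Si](C)(C)C(C)(C)C)c1ccc(OCc9ccccc9)cc1O[C@H](c1ccc(OCc9ccccc9)c(OCc9ccccc9)c1)C=C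
F12 | step 9 | [4,5-bis(benzyloxy)-2-{(1E)-3-[(tert-butyldimethylsilyl)oxy]prop-1-en-1-yl}phenyl][4-(benzyloxy)-2-{[(1S)-1-[3,4-bis(benzyloxy)phenyl]prop-2-en-1-yl]oxy}phenyl]methanone | O=C(c1cc(OCc9ccccc9)c(OCc9ccccc9)cc1/C=C/CO[Si](C)(C)C(C)(C)C)c1ccc(OCc9ccccc9)cc1O[C@H](c1ccc(OCc9ccccc9)c(OCc9ccccc9)c1)C=C
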